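**Retrosynthetic overview**
1. Feature used: ring B (C10, C1–C5) meets ring A (C5–C10) at the C5–C10 bond, which joins the quaternary C5 to the tertiary carbinol C10, and C10 stands 1,5 to the C8 carbonyl through C5–C6–C7.
2. End game: the C9 angelate and the C3 acetate go on last; the C7 acetyl comes from Stille acetylation of a C7 iodide, and the C6=C7 bond from Saegusa oxidation of a saturated cis-ketol.
3. Ring A (second ring): intramolecular aldol of C9 onto C10 in a 2,2-disubstituted cyclohexanone that carries a 3-oxo-4-silyloxybutyl chain on C5.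
4. Ring B (first ring): de Mayo sequence on an acyclic 1,3-diketone, a [2+2] photocycloaddition of its C10=C7 enol to the C5=C6 isopropenyl terminus (bonds C5–C10 and C6–C7), then retro-aldol cleavage of C7–C10.
5. The diketone comes from a Weinreb amide and the enolate of silyl-protected hydroxyacetone; C3 and C4 come from an anti-selective catalytic asymmetric allylboration of methyl 4-oxobutanoate.

Key step: step 6

Remark 1: atom labels C1–C10 are the decalin positions defined in line 1; β means the face of the C5 methyl group, α the opposite face.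
Remark 2: (E)-2-bromobut-2-ene (methyl groups cis), 1-(tert-butyldimethylsilyloxy)propan-2-one and angelic acid are taken as commercial.
Remark 3: the (R)-phosphoric acid in step 2 is assumed to direct the allyl group to the Re face of the aldehyde; if the sense proves opposite, the (S)-catalyst is used.

**Step 1**
Reactants: 1 (E)-2-bromobut-2-ene
Product: 3 (E)-4,4,5,5-tetramethyl-2-(2-methylbut-2-en-1-yl)-1,3,2-dioxaborolane, via (Z)-but-2-en-2-yllithium 2 (not isolated)
Conditions: t-BuLi (2.0 equiv), Et2O, −78 °C; then ICH2Bpin, −78 °C → rt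
Reagents that add atoms: 2-(iodomethyl)-4,4,5,5-tetramethyl-1,3,2-dioxaborolane, ICB1OC(C)(C)C(C)(C)O1
Why: Bromine–lithium exchange keeps the alkene geometry, and the boron ate complex rearranges by 1,2-shift with loss of iodide (Matteson-type homologation), so the E allylic boronate forms without an allyl-metal species that could scramble the double bond.

**Step 2**
Reactants: 3 (E)-4,4,5,5-tetramethyl-2-(2-methylbut-2-en-1-yl)-1,3,2-dioxaborolane; 4 methyl 4-oxobutanoate
Product: 6 (S)-5-[(R)-3-methylbut-3-en-2-yl]dihydrofuran-2(3H)-one, via methyl (4S,5R)-4-hydroxy-5,6-dimethylhept-6-enoate 5 (not isolated)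
Conditions: (R)-3,3'-bis(2,4,6-triisopropylphenyl)-1,1'-binaphthyl-2,2'-diyl hydrogen phosphate [(R)-TRIP] (5 mol %), 4 Å MS, toluene, −30 °C; aq. work-up; p-TsOH·H2O (cat.), CH2Cl2, rt
Reagents that add atoms: none
Why: Chiral phosphoric acid-catalysed allylboration through a closed chair transition state (type 1), in which the E γ-methyl group lies equatorial (anti C3/C4 pair) and the catalyst sends the boronate to the Re face (C3 S, C4 R); the γ-hydroxy ester then closes to the γ-lactone under acid.

**Step 3**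
Reactants: 6 (S)-5-[(R)-3-methylbut-3-en-2-yl]dihydrofuran-2(3H)-one
Product: 7 (4S,5R)-4-hydroxy-N-methoxy-N,5,6-trimethylhept-6-enamide
Conditions: MeNH(OMe)·HCl (3 equiv), i-PrMgCl (6 equiv), THF, −20 → 0 °C; aq. NH4Cl
Reagents that add atoms: N,O-dimethylhydroxylamine hydrochloride, CNOC.Cl
Why: Aminolysis of the lactone by the chloromagnesium amide (Weinreb amide formation) opens the ring to a stable magnesium chelate and touches no stereocentre.

**Step 4**
Reactants: 7 (4S,5R)-4-hydroxy-N-methoxy-N,5,6-trimethylhept-6-enamide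
Product: 8 (4S,5R)-N-methoxy-N,5,6-trimethyl-4-(triethylsilyloxy)hept-6-enamide
Conditions: Et3SiCl, imidazole, DMF, 0 °C → rt
Reagents that add atoms: chlorotriethylsilane, CC[Si](Cl)(CC)CC
Why: Routine silylation of the secondary alcohol, done at once so that the γ-hydroxy amide cannot relactonise; the triethylsilyl group is chosen so that it falls in step 11 while the C9 tert-butyldimethylsilyl ether stays.

**Step 5**
Reactants: 8 (4S,5R)-N-methoxy-N,5,6-trimethyl-4-(triethylsilyloxy)hept-6-enamide; 9 1-(tert-butyldimethylsilyloxy)propan-2-one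
Product: 11 (7S,8R)-1-(tert-butyldimethylsilyloxy)-8,9-dimethyl-7-(triethylsilyloxy)dec-9-ene-2,4-dione (mainly as the enol), via lithium 3-(tert-butyldimethylsilyloxy)prop-1-en-2-olate 10 (not isolated)
Conditions: 9 (2.5 equiv), LDA (LiN(i-Pr)2, 2.4 equiv), THF, −78 °C; then 8, −78 → 0 °C; aq. NH4Cl
Reagents that add atoms: none
Why: LDA deprotonates the silyloxy ketone kinetically at its methyl group and the enolate is acylated by the Weinreb amide (crossed Claisen-type condensation), whose tetrahedral chelate lasts until work-up and so prevents a second addition.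

**Step 6 (key step)**
Reactants: 11 (7S,8R)-1-(tert-butyldimethylsilyloxy)-8,9-dimethyl-7-(triethylsilyloxy)dec-9-ene-2,4-dione
Product: 13 (2R,3R,4S)-2-[4-(tert-butyldimethylsilyloxy)-3-oxobutyl]-2,3-dimethyl-4-(triethylsilyloxy)cyclohexan-1-one, via bicyclo[4.2.0]octan-1-ol photoadduct 12 (not isolated)
Conditions: hν (medium-pressure Hg lamp, Pyrex, λ > 300 nm), degassed cyclohexane (0.005 M), 15 °C, stopped at full conversion; then SiO2, CH2Cl2, rt
Reagents that add atoms: none
Why: Excitation of the hydrogen-bonded enol (C10(OH)=C7–C8=O) lets C10 bond to C5 of the tethered 1,1-disubstituted alkene and the 1,4-biradical close C7–C6; cyclobutanol 12 is a strained β-hydroxy ketone and opens by retro-aldol cleavage of C7–C10, which returns C10 as the ring ketone and leaves C6–C7–C8(=O)–C9 as the side chain on C5. The closest known reaction type is the intramolecular de Mayo reaction of 1,3-diketone enols (and the related enone–alkene [2+2] photocycloadditions) with a four-atom tether. Ring B closes in the 6-exo-trig mode (C10 onto C5, C6 outside the ring), and the four-membered ring closes by radical recombination and is cleaved again. The one lasting new stereocentre, quaternary C5, is controlled by the C3 and C4 centres through a chair-like closure with the C3 silyloxy group equatorial and the C4 methyl axial, in which C10 meets the alkene face that puts the C5 methyl cis to the C4 methyl, since the opposite face would force C7 syn-axial to that methyl. The step needs the straight (C10–C5, C7–C6) and not the crossed orientation, which the four-atom tether secures because only the six-membered first closure is within reach, and it needs this chair and not the flipped one (axial silyloxy group, equatorial C4 methyl) that leads to the C5 epimer. Against the flipped chair the substrate offers the equatorial preference of the silyl ether, which would there be syn-axial to the reacting methylene; this bias is moderate, so the C5 epimer is the by-product to expect and should be removable by chromatography of 13.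

**Step 7**
Reactants: 13 (2R,3R,4S)-2-[4-(tert-butyldimethylsilyloxy)-3-oxobutyl]-2,3-dimethyl-4-(triethylsilyloxy)cyclohexan-1-one
Product: 14 (1S,4aR,5R,6S,8aR)-1-(tert-butyldimethylsilyloxy)-8a-hydroxy-4a,5-dimethyl-6-(triethylsilyloxy)octahydronaphthalen-2(1H)-one (cis-ketol; 9α-OTBS, 10β-OH, 3β-OSiEt3)
Conditions: NaOMe (0.2 equiv), MeOH/THF, −10 → 0 °C; AcOH quench
Reagents that add atoms: none
Why: Base-mediated intramolecular aldol addition (the ketol stage of a Robinson annulation) under equilibrating conditions: the side chain is axial on ring B (the other chair would set the C3 silyloxy group and the C5 methyl 1,3-diaxial), so C9 can only attack C10 equatorially and the 10-OH ends cis to the C5 methyl, while C9 settles with its silyloxy group equatorial on ring A (trans to the 10-OH) because the axial epimer is 1,3-diaxial to the C5 methyl; the low temperature keeps the ketol from dehydrating.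

**Step 8**
Reactants: 14 cis-ketol
Product: 15 C7–C8 enol trimethylsilyl ether 10-O-trimethylsilyl ether of 14 (9α-OTBS, 3β-OSiEt3 unchanged)
Conditions: LDA (LiN(i-Pr)2, 2.5 equiv), Me3SiCl (5 equiv), THF, −78 °C (in situ quench); Et3N, → 0 °C
Reagents that add atoms: chlorotrimethylsilane, C[Si](C)(C)Cl
Why: Kinetic deprotonation at the less hindered C7 methylene (C9 is a methine flanked by the quaternary C10) with in situ silylation gives the C7–C8 silyl enol ether and silylates the tertiary alkoxide, and fast enolisation of the C8 ketone removes the acceptor that a retro-aldol opening would need.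

**Step 9**
Reactants: 15 bis-trimethylsilyl compound
Product: 16 C6=C7 enone: 1-(tert-butyldimethylsilyloxy)-4a,5-dimethyl-6-(triethylsilyloxy)-8a-(trimethylsilyloxy)-4a,5,6,7,8,8a-hexahydronaphthalen-2(1H)-one (configuration as in 14)
Conditions: Pd(OAc)2 (1.1 equiv), MeCN, rt
Reagents that add atoms: none
Why: Saegusa–Ito oxidation: palladation of the silyl enol ether at C7 and β-hydride elimination, which can only use the C6 hydrogens because C5 is quaternary.

**Step 10**
Reactants: 16 enone
Product: 17 3-iodo derivative of 16 (iodine on C7)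
Conditions: I2 (2 equiv), pyridine/CH2Cl2, 4-(dimethylamino)pyridine (cat.), rt
Reagents that add atoms: iodine, II
Why: α-Iodination of the enone by conjugate addition of pyridine, iodination of the enolate at C7 and loss of pyridine (addition–elimination), which can place iodine only on the α-carbon.

**Step 11**
Reactants: 17 α-iodoenone
Product: 19 3-acetyl-1-(tert-butyldimethylsilyloxy)-6,8a-dihydroxy-4a,5-dimethyl-4a,5,6,7,8,8a-hexahydronaphthalen-2(1H)-one (9α-OTBS, 10β-OH, 3β-OH), via 7-(1-ethoxyvinyl) enone 18 (not isolated)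
Conditions: Bu3Sn–C(OEt)=CH2 (1.5 equiv), PdCl2(PPh3)2 (5 mol %), CuI (10 mol %), DMF, 50 °C; then 1 M HCl, THF, rt
Reagents that add atoms: tributyl(1-ethoxyvinyl)stannane, CCCC[Sn](CCCC)(CCCC)C(=C)OCC; water, O
Why: Stille coupling of the α-iodoenone with the 1-ethoxyvinyl stannane (a masked acetyl group), then mild acid hydrolysis, which unveils the C7 acetyl group and also cleaves the tertiary trimethylsilyl and the secondary triethylsilyl ethers, while the hindered, electron-poor α-keto tert-butyldimethylsilyl ether at C9 should survive.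

**Step 12**
Reactants: 19 diol
Product: 20 6-O-acetate of 19 (3β-OAc, 9α-OTBS, 10β-OH)
Conditions: Ac2O (1.5 equiv), pyridine, CH2Cl2, 0 °C → rt
Reagents that add atoms: acetic anhydride, CC(=O)OC(C)=O
Why: Acetylation of the only secondary hydroxyl (C3); the tertiary C10 hydroxyl does not react with acetic anhydride/pyridine under these conditions.

**Step 13**
Reactants: 20 acetate
Product: 21 3-acetyl-6-acetoxy-1,8a-dihydroxy-4a,5-dimethyl-4a,5,6,7,8,8a-hexahydronaphthalen-2(1H)-one (9α-OH, 10β-OH, 3β-OAc)
Conditions: HF·pyridine, THF/pyridine, 0 °C → rt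
Reagents that add atoms: none
Why: Fluoride cleavage of the silyl ether under buffered, non-basic conditions that leave the acetate, the β-hydroxy ketone and the doubly activated enone alone.

**Step 14**
Reactants: 21 diol acetate; 22 angelic acid ((Z)-2-methylbut-2-enoic acid)
Product: 24 CNP0196241.1, (1S,4aR,5R,6S,8aR)-3-acetyl-6-acetoxy-8a-hydroxy-4a,5-dimethyl-2-oxo-1,2,4a,5,6,7,8,8a-octahydronaphthalen-1-yl (Z)-2-methylbut-2-enoate, via angelic 2,4,6-trichlorobenzoic anhydride 23 (not isolated)
Conditions: 22 (3 equiv), 2,4,6-trichlorobenzoyl chloride (3 equiv), Et3N (3 equiv), toluene, rt; then 21, toluene, 75 °C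
Reagents that add atoms: none
Why: Yamaguchi-type esterification, in which the mixed anhydride acylates the secondary C9 hydroxyl at the less hindered angeloyl carbonyl without a nucleophilic catalyst, conditions known to keep the Z geometry of angelates; the tertiary hydroxyl does not react.

**Compound list**
1 | (E)-2-bromobut-2-ene | C/C=C(\C)Br | starting material
2 | (Z)-but-2-en-2-yllithium | C/C=C(\C)[Li] | intermediate (not isolated)
3 | (E)-4,4,5,5-tetramethyl-2-(2-methylbut-2-en-1-yl)-1,3,2-dioxaborolane | C/C=C(\C)CB1OC(C)(C)C(C)(C)O1 | intermediate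
4 | methyl 4-oxobutanoate | COC(=O)CCC=O | starting material
5 | methyl (4S,5R)-4-hydroxy-5,6-dimethylhept-6-enoate | CC(=C)[C@@H](C)[C@H](CCC(=O)OC)O | intermediate (not isolated)
6 | (S)-5-[(R)-3-methylbut-3-en-2-yl]dihydrofuran-2(3H)-one | CC(=C)[C@@H](C)[C@@H]1CCC(=O)O1 | intermediate
7 | (4S,5R)-4-hydroxy-N-methoxy-N,5,6-trimethylhept-6-enamide | CC(=C)[C@@H](C)[C@H](CCC(=O)N(C)OC)O | intermediate
8 | (4S,5R)-N-methoxy-N,5,6-trimethyl-4-(triethylsilyloxy)hept-6-enamide | CC(=C)[C@@H](C)[C@H](CCC(=O)N(C)OC)O[Si](CC)(CC)CC | intermediate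
9 | 1-(tert-butyldimethylsilyloxy)propan-2-one | CC(=O)CO[Si](C)(C)C(C)(C)C | starting material
10 | lithium 3-(tert-butyldimethylsilyloxy)prop-1-en-2-olate | [Li]OC(=C)CO[Si](C)(C)C(C)(C)C | intermediate (not isolated)
11 | (7S,8R)-1-(tert-butyldimethylsilyloxy)-8,9-dimethyl-7-(triethylsilyloxy)dec-9-ene-2,4-dione | CC(=C)[C@@H](C)[C@H](CCC(=O)CC(=O)CO[Si](C)(C)C(C)(C)C)O[Si](CC)(CC)CC | intermediate (key-step precursor)
12 | cis-fused bicyclo[4.2.0]octan-1-ol photoadduct (C10–C5 and C7–C6 bonds; 10-OH cis to the C5 methyl; C7 epimers) | O[C@]12CC[C@H](O[Si](CC)(CC)CC)[C@H](C)[C@@]1(C)CC2C(=O)CO[Si](C)(C)C(C)(C)C | intermediate (not isolated)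
13 | (2R,3R,4S)-2-[4-(tert-butyldimethylsilyloxy)-3-oxobutyl]-2,3-dimethyl-4-(triethylsilyloxy)cyclohexan-1-one | O=C1CC[C@H](O[Si](CC)(CC)CC)[C@H](C)[C@@]1(C)CCC(=O)CO[Si](C)(C)C(C)(C)C | intermediate (key-step product)
14 | (1S,4aR,5R,6S,8aR)-1-(tert-butyldimethylsilyloxy)-8a-hydroxy-4a,5-dimethyl-6-(triethylsilyloxy)octahydronaphthalen-2(1H)-one | CC(C)(C)[Si](C)(C)O[C@@H]1C(=O)CC[C@]2(C)[C@@H](C)[C@@H](O[Si](CC)(CC)CC)CC[C@]12O | intermediate
15 | C7–C8 enol trimethylsilyl ether 10-O-trimethylsilyl ether of 14 | CC(C)(C)[Si](C)(C)O[C@@H]1C(O[Si](C)(C)C)=CC[C@]2(C)[C@@H](C)[C@@H](O[Si](CC)(CC)CC)CC[C@]12O[Si](C)(C)C | intermediate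
16 | 1-(tert-butyldimethylsilyloxy)-4a,5-dimethyl-6-(triethylsilyloxy)-8a-(trimethylsilyloxy)-4a,5,6,7,8,8a-hexahydronaphthalen-2(1H)-one | CC(C)(C)[Si](C)(C)O[C@@H]1C(=O)C=C[C@]2(C)[C@@H](C)[C@@H](O[Si](CC)(CC)CC)CC[C@]12O[Si](C)(C)C | intermediate
17 | 3-iodo derivative of 16 | CC(C)(C)[Si](C)(C)O[C@@H]1C(=O)C(I)=C[C@]2(C)[C@@H](C)[C@@H](O[Si](CC)(CC)CC)CC[C@]12O[Si](C)(C)C | intermediate
18 | 3-(1-ethoxyvinyl) derivative of 16 | CC(C)(C)[Si](C)(C)O[C@@H]1C(=O)C(C(=C)OCC)=C[C@]2(C)[C@@H](C)[C@@H](O[Si](CC)(CC)CC)CC[C@]12O[Si](C)(C)C | intermediate (not isolated)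
19 | 3-acetyl-1-(tert-butyldimethylsilyloxy)-6,8a-dihydroxy-4a,5-dimethyl-4a,5,6,7,8,8a-hexahydronaphthalen-2(1H)-one | CC(C)(C)[Si](C)(C)O[C@@H]1C(=O)C(C(C)=O)=C[C@]2(C)[C@@H](C)[C@@H](O)CC[C@]12O | intermediate
20 | 6-O-acetate of 19 | CC(C)(C)[Si](C)(C)O[C@@H]1C(=O)C(C(C)=O)=C[C@]2(C)[C@@H](C)[C@@H](OC(C)=O)CC[C@]12O | intermediate
21 | 3-acetyl-6-acetoxy-1,8a-dihydroxy-4a,5-dimethyl-4a,5,6,7,8,8a-hexahydronaphthalen-2(1H)-one | O[C@@H]1C(=O)C(C(C)=O)=C[C@]2(C)[C@@H](C)[C@@H](OC(C)=O)CC[C@]12O | intermediate
22 | angelic acid, (Z)-2-methylbut-2-enoic acid | C/C=C(/C)C(=O)O | starting material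
23 | angelic 2,4,6-trichlorobenzoic anhydride | C/C=C(/C)C(=O)OC(=O)c1c(Cl)cc(Cl)cc1Cl | intermediate (not isolated)
24 | CNP0196241.1 | C/C=C(/C)C(=O)O[C@@H]1C(=O)C(C(C)=O)=C[C@]2(C)[C@@H](C)[C@@H](OC(C)=O)CC[C@]12O | target

**Step count**
Total: 14 steps. Longest linear sequence: 14 steps (1 → 24); 4, 9 and 22 enter as commercial materials.

**Steps most likely to fail**

Step 6. The likely failure is poor facial selectivity at C5: closure through the flipped chair (axial silyloxy group, equatorial C4 methyl) would give the C5 epimer, helped by the methyl–methyl contact in the desired chair. Crossed addition or secondary photochemistry of the product ketones could add to the loss.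
Fallback (sets out from 8 and 9, returns at 13): the quaternary centre is built in the ground state by a Michael addition. Amide 8 is reduced (i-Bu2AlH, THF, −78 °C) to (4S,5R)-5,6-dimethyl-4-(triethylsilyloxy)hept-6-enal F1. Ozonolysis (O3, CH2Cl2, −78 °C; Me2S) gives (4S,5S)-5-methyl-6-oxo-4-(triethylsilyloxy)heptanal F2. SmI2 (THF, t-BuOH) closes ring B by ketone–aldehyde pinacol coupling to 2,3-dimethyl-4-(triethylsilyloxy)cyclohexane-1,2-diol F3. Parikh–Doering oxidation (SO3·pyridine, DMSO, i-Pr2NEt) of the secondary hydroxyl gives 2-hydroxy-2,3-dimethyl-4-(triethylsilyloxy)cyclohexan-1-one F4, and SmI2 (THF/MeOH) removes the tertiary α-hydroxyl to give 2,3-dimethyl-4-(triethylsilyloxy)cyclohexan-1-one F5. Ketone 9 is converted (LiN(i-Pr)2; CH2=NMe2 iodide) into 1-(tert-butyldimethylsilyloxy)-4-(dimethylamino)butan-2-one F6, methylated (MeI) to [4-(tert-butyldimethylsilyloxy)-3-oxobutyl]trimethylammonium iodide F7 and eliminated (NaHCO3) to 1-(tert-butyldimethylsilyloxy)but-3-en-2-one F8. Base-catalysed Michael addition of F5 to F8 (KOt-Bu cat., t-BuOH/THF, 0 °C) takes place at the more substituted α-carbon and anti to the neighbouring C4 methyl group, the classical way to a cis-vicinal dimethyl pair, and gives 13.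

Step 7. The likely failures are enolisation of the ring ketone at C1 with bridged aldol addition onto C8, and an aldol equilibrium that lies on the side of the open diketone for the hindered α-silyloxy nucleophile.
Fallback (sets out from 8, returns at 16): the C9 oxygen is introduced after ring A is closed. Amide 8 is acylated with the lithium enolate of acetone to (7S,8R)-8,9-dimethyl-7-(triethylsilyloxy)dec-9-ene-2,4-dione F9. Irradiation as in step 6 gives (2R,3R,4S)-2,3-dimethyl-2-(3-oxobutyl)-4-(triethylsilyloxy)cyclohexan-1-one F10. NaOEt (cat.), EtOH, −10 °C closes, with the unhindered methyl group as the nucleophile (the ketol stage of a Robinson annulation), 10β-hydroxy-4β,5β-dimethyl-3β-(triethylsilyloxy)-cis-decalin-8-one F11. In situ silylation as in step 8 gives the C7–C8 enol trimethylsilyl ether 10-O-trimethylsilyl ether F12, and Pd(OAc)2 gives 4β,5β-dimethyl-3β-(triethylsilyloxy)-10β-(trimethylsilyloxy)-cis-decal-6-en-8-one F13. With C7 now sp2, LiN(i-Pr)2 can form only the C8–C9 enolate, and 2-(phenylsulfonyl)-3-phenyloxaziridine hydroxylates it to the 9α-hydroxy enone F14; the equatorial 9α epimer is also the thermodynamic one. t-BuMe2SiOTf/2,6-lutidine then gives 16.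

Step 14. The likely failures are slow acylation of the hindered C9 hydroxyl, isomerisation of the Z angeloyl unit to the E (tigloyl) form during prolonged heating with base, and base-induced retro-aldol opening of ring A.
Fallback (sets out from 21, returns at 24): the angelate is built on the alcohol instead of being transferred. Alcohol 21 is acylated with the saturated, unhindered 2-(diphenoxyphosphoryl)propanoic acid (N,N'-diisopropylcarbodiimide, 4-(dimethylamino)pyridine cat., CH2Cl2) to the 9-O-[2-(diphenoxyphosphoryl)propanoyl] ester F15. A Z-selective Horner–Wadsworth–Emmons reaction of the Ando type with acetaldehyde (NaI, DBU, THF, −78 → 0 °C) then gives 24.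

**Further compounds**
F1 | step 6 | (4S,5R)-5,6-dimethyl-4-(triethylsilyloxy)hept-6-enal | CC(=C)[C@@H](C)[C@H](CCC=O)O[Si](CC)(CC)CC
F2 | step 6 | (4S,5S)-5-methyl-6-oxo-4-(triethylsilyloxy)heptanal | CC(=O)[C@@H](C)[C@H](CCC=O)O[Si](CC)(CC)CC
F3 | step 6 | 2,3-dimethyl-4-(triethylsilyloxy)cyclohexane-1,2-diol (C3/C4 centres of 8 kept; diol epimers) | OC1CC[C@H](O[Si](CC)(CC)CC)[C@H](C)C1(C)O
F4 | step 6 | 2-hydroxy-2,3-dimethyl-4-(triethylsilyloxy)cyclohexan-1-one | O=C1CC[C@H](O[Si](CC)(CC)CC)[C@H](C)C1(C)O
F5 | step 6 | 2,3-dimethyl-4-(triethylsilyloxy)cyclohexan-1-one (C2 epimers) | O=C1CC[C@H](O[Si](CC)(CC)CC)[C@H](C)C1C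
F6 | step 6 | 1-(tert-butyldimethylsilyloxy)-4-(dimethylamino)butan-2-one | CN(C)CCC(=O)CO[Si](C)(C)C(C)(C)C
F7 | step 6 | [4-(tert-butyldimethylsilyloxy)-3-oxobutyl]trimethylammonium iodide | C[N+](C)(C)CCC(=O)CO[Si](C)(C)C(C)(C)C.[I-]
F8 | step 6 | 1-(tert-butyldimethylsilyloxy)but-3-en-2-one | C=CC(=O)CO[Si](C)(C)C(C)(C)C
F9 | step 7 | (7S,8R)-8,9-dimethyl-7-(triethylsilyloxy)dec-9-ene-2,4-dione | CC(=C)[C@@H](C)[C@H](CCC(=O)CC(C)=O)O[Si](CC)(CC)CC
F10 | step 7 | (2R,3R,4S)-2,3-dimethyl-2-(3-oxobutyl)-4-(triethylsilyloxy)cyclohexan-1-one | O=C1CC[C@H](O[Si](CC)(CC)CC)[C@H](C)[C@@]1(C)CCC(C)=O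
F11 | step 7 | 10β-hydroxy-4β,5β-dimethyl-3β-(triethylsilyloxy)-cis-decalin-8-one | C1C(=O)CC[C@]2(C)[C@@H](C)[C@@H](O[Si](CC)(CC)CC)CC[C@]12O
F12 | step 7 | C7–C8 enol trimethylsilyl ether 10-O-trimethylsilyl ether of F11 | C1C(O[Si](C)(C)C)=CC[C@]2(C)[C@@H](C)[C@@H](O[Si](CC)(CC)CC)CC[C@]12O[Si](C)(C)C
F13 | step 7 | 4β,5β-dimethyl-3β-(triethylsilyloxy)-10β-(trimethylsilyloxy)-cis-decal-6-en-8-one | C1C(=O)C=C[C@]2(C)[C@@H](C)[C@@H](O[Si](CC)(CC)CC)CC[C@]12O[Si](C)(C)C
F14 | step 7 | 9α-hydroxy derivative of F13 | O[C@@H]1C(=O)C=C[C@]2(C)[C@@H](C)[C@@H](O[Si](CC)(CC)CC)CC[C@]12O[Si](C)(C)C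
F15 | step 14 | 9-O-[2-(diphenoxyphosphoryl)propanoyl] ester of 21 | CC(C(=O)O[C@@H]1C(=O)C(C(C)=O)=C[C@]2(C)[C@@H](C)[C@@H](OC(C)=O)CC[C@]12O)P(=O)(Oc1ccccc1)Oc1ccccc1
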